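## Retrosynthetic overview

1. Target 16 is cut at the CH2 bridge between the two pyranone C3 atoms (Mannich / amine elimination / Michael) into the chiral tetralone–pyranone 11, the achiral naphthyl–pyranone 13 and a one-carbon iminium salt.
2. Both 11 and 13 come from one open-chain 1,5-diketone 10. A catalytic asymmetric 6-enolexo aldol with dynamic kinetic resolution gives 11 (both stereocentres set together). Acid-mediated aldol condensation and aromatization gives 13.
3. 10 comes from benzoylation of the benzylic CH2 of 7, then removal of the benzyl and methyl ethers.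
4. 7 comes from aryne acyl-alkylation (3-methoxybenzyne inserted into the acetyl–CH2 bond) of acetonylpyranone 4, made by acylating the 6-methyl group of benzyl-protected triacetic acid lactone.
5. Ring order: the pyranone (1) and the benzene ring (aryne precursor 5) are bought; the tetralone carbocycle (step 6) and the second naphthalene ring (step 7) are formed last; then the two halves are bridged.

Assumption: the facial selectivity of the catalyst in step 6 rests on a transition-state model only; the first run settles the choice between the quinine- and quinidine-derived amines.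

## Route

Step 1
Reactants: 1 4-hydroxy-6-methyl-2H-pyran-2-one
Product: 2 4-(benzyloxy)-6-methyl-2H-pyran-2-one
Conditions: BnBr (1.1 equiv), K2CO3 (1.0 equiv), DMF, 25 °C
Reagents that add atoms: benzyl bromide, BrCc1ccccc1
Why: Williamson-type O-alkylation of the vinylogous acid at its 4-oxygen (the usual site under carbonate in DMF), which removes the acidic proton that would quench the carbanion and aryne chemistry of steps 2–4.

Step 2
Reactants: 2 4-(benzyloxy)-6-methyl-2H-pyran-2-one; 3 N-methoxy-N-methylacetamide
Product: 4 4-(benzyloxy)-6-(2-oxopropyl)-2H-pyran-2-one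
Conditions: LiN(SiMe3)2 (2.1 equiv), THF, −78 °C; then 3 (1.2 equiv), −78 → −20 °C; aq. NH4Cl
Reagents that add atoms: none
Why: LiN(SiMe3)2 deprotonates the 6-methyl group (vinylogous ester dienolate, the established site for 4-alkoxy-6-methyl-2-pyranones) and the carbanion acylates the Weinreb amide, whose chelated tetrahedral adduct prevents double addition (Weinreb ketone synthesis).

Step 3
Reactants: 4 4-(benzyloxy)-6-(2-oxopropyl)-2H-pyran-2-one; 5 3-methoxy-2-(trimethylsilyl)phenyl trifluoromethanesulfonate
Product: 7 6-(2-acetyl-3-methoxybenzyl)-4-(benzyloxy)-2H-pyran-2-one, via 3-methoxybenzyne 6 (not isolated)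
Conditions: 5 (1.25 equiv), CsF (2.5 equiv), MeCN, 80 °C
Reagents that add atoms: none
Why: aryne acyl-alkylation (formal insertion of an aryne into the C–C σ bond of a β-dicarbonyl compound): the enolate carbon of the vinylogous β-keto ester adds to 6 meta to OMe, the aryl anion formed next to OMe closes onto the acetyl C=O, and fragmentation of the benzocyclobutenoxide places the acetyl group between OMe and the new CH2, giving the required 1,2,3-pattern.

Step 4
Reactants: 7 6-(2-acetyl-3-methoxybenzyl)-4-(benzyloxy)-2H-pyran-2-one; 8 N-methoxy-N-methylbenzamide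
Product: 9 rac-6-[1-(2-acetyl-3-methoxyphenyl)-2-oxo-2-phenylethyl]-4-(benzyloxy)-2H-pyran-2-one
Conditions: LiN(SiMe3)2 (2.1 equiv), THF, −78 °C; then 8 (1.2 equiv), −78 → 0 °C; aq. NH4Cl
Reagents that add atoms: none
Why: the CH2 between the aryl ring and pyranone C6 is the most acidic C–H of 7 (well below the hindered, twisted aryl methyl ketone), so deprotonation at −78 °C and C-acylation with the Weinreb amide (crossed Claisen-type acylation) give the β-keto compound; its new stereocentre is labile and is left racemic on purpose.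

Step 5
Reactants: 9 rac-6-[1-(2-acetyl-3-methoxyphenyl)-2-oxo-2-phenylethyl]-4-(benzyloxy)-2H-pyran-2-one
Product: 10 rac-6-[1-(2-acetyl-3-hydroxyphenyl)-2-oxo-2-phenylethyl]-4-hydroxy-2H-pyran-2-one
Conditions: BCl3 (4 equiv), C6HMe5 (3 equiv), CH2Cl2, −78 → 0 °C; then H2O, 0 °C
Reagents that add atoms: none
Why: BCl3 cleaves the benzyl vinylogous ester at low temperature (benzyl cation trapped by pentamethylbenzene, Friedel–Crafts alkylation) and, by chelation between the acetyl oxygen and the ortho OMe, the aryl methyl ether on warming to 0 °C; the cold, short, acid-only regime avoids the amine or base that would start the aldol closure.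

Step 6
Reactants: 10 rac-6-[1-(2-acetyl-3-hydroxyphenyl)-2-oxo-2-phenylethyl]-4-hydroxy-2H-pyran-2-one
Product: 11 (3R,4R)-3,8-dihydroxy-4-(4-hydroxy-2-oxo-2H-pyran-6-yl)-3-phenyl-3,4-dihydronaphthalen-1(2H)-one
Conditions: 9-amino-9-deoxy-epi-quinine or 9-amino-9-deoxy-epi-quinidine (20 mol%, whichever pseudoenantiomer delivers the (3R,4R) product), H2O (5 equiv), THF, 0 → 25 °C, 48 h, N2
Reagents that add atoms: none
Why: Proposed new method: a primary-amine-catalysed 6-enolexo ketone–ketone aldol cyclization with dynamic kinetic resolution, in which the methine C–H of 10 (α to the benzoyl group, the aryl ring and the vinylogous lactone) epimerizes fast through its enol in the amine / pyranone-acid buffer (the 4-hydroxypyranone, pKa about 5, is the built-in acid co-catalyst), the catalyst NH2 condenses with the 2-hydroxyaryl methyl ketone to a ketimine/enamine whose nitrogen is held on the phenol side by an O–H···N hydrogen bond so that the nucleophilic CH2 faces the benzoyl group and C–C rather than N–C closure occurs, and the protonated quinuclidine hydrogen-bonds to the benzoyl oxygen and selects one ketone face of one substrate enantiomer in a half-chair transition state with the pyranone pseudoaxial (no peri strain) and phenyl pseudoequatorial, setting C3 (R) and C4 (R) together with OH trans to the pyranone before hydrolysis of the product iminium turns the catalyst over; the closest known reaction type is the amine-catalysed intramolecular enolexo aldolization (Hajos–Parrish–Eder–Sauer–Wiechert type) and cinchona primary-amine enamine catalysis of ketones, neither shown with dynamic resolution of an α-stereocentre next to an aryl ketone acceptor.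

Step 7
Reactants: 10 rac-6-[1-(2-acetyl-3-hydroxyphenyl)-2-oxo-2-phenylethyl]-4-hydroxy-2H-pyran-2-one
Product: 13 6-(4,5-dihydroxy-2-phenylnaphthalen-1-yl)-4-hydroxy-2H-pyran-2-one, via stereorandom aldol adduct 12 (not isolated)
Conditions: TsOH·H2O (20 mol%), toluene/1,4-dioxane (4:1), 90 °C, N2
Reagents that add atoms: none
Why: Brønsted acid-catalysed intramolecular aldol condensation of the methyl ketone enol onto the benzoyl group, loss of the tertiary benzylic OH and tautomerization of the naphthalen-1(4H)-one to the naphthol; aromatization makes the sequence irreversible and erases both stereocentres, so racemic 10 serves.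

Step 8
Reactants: 13 6-(4,5-dihydroxy-2-phenylnaphthalen-1-yl)-4-hydroxy-2H-pyran-2-one; 11 (3R,4R)-3,8-dihydroxy-4-(4-hydroxy-2-oxo-2H-pyran-6-yl)-3-phenyl-3,4-dihydronaphthalen-1(2H)-one
Product: 16 wailupemycin I, via Mannich base 14 (not isolated), via methylenepyrandione 15 (not isolated)
Conditions: 13, CH2=NMe2+ I− (1.0 equiv), MeCN, 0 → 25 °C, 1 h; then NaOAc (1.0 equiv), 11 (1.0 equiv), 40 °C
Reagents that add atoms: N,N-dimethylmethyleneiminium iodide (Eschenmoser's salt), C=[N+](C)C.[I-]
Why: Mannich reaction of the iminium salt at C3 of the 4-hydroxypyranone of 13 (its most nucleophilic carbon), E1cB loss of dimethylamine from the zwitterion to the 3-methylidene-2,4-dione and Michael addition of C3 of 11 (the Knoevenagel–Michael logic of dicoumarol formation, run stepwise so that only the crossed dimer forms); the acetate buffer at 40 °C leaves the β-hydroxy ketone and both stereocentres untouched.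

## Compound list

1 | 4-hydroxy-6-methyl-2H-pyran-2-one (triacetic acid lactone) | Cc1cc(O)cc(=O)o1 | starting material
2 | 4-(benzyloxy)-6-methyl-2H-pyran-2-one | Cc1cc(OCc2ccccc2)cc(=O)o1 | intermediate
3 | N-methoxy-N-methylacetamide | CC(=O)N(C)OC | starting material
4 | 4-(benzyloxy)-6-(2-oxopropyl)-2H-pyran-2-one | CC(=O)Cc1cc(OCc2ccccc2)cc(=O)o1 | intermediate
5 | 3-methoxy-2-(trimethylsilyl)phenyl trifluoromethanesulfonate | COc1cccc(OS(=O)(=O)C(F)(F)F)c1[Si](C)(C)C | starting material
6 | 3-methoxybenzyne (3-methoxy-1,2-didehydrobenzene) | COC1=CC=CC#C1 | intermediate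
7 | 6-(2-acetyl-3-methoxybenzyl)-4-(benzyloxy)-2H-pyran-2-one | CC(=O)c1c(OC)cccc1Cc1cc(OCc2ccccc2)cc(=O)o1 | intermediate
8 | N-methoxy-N-methylbenzamide | CON(C)C(=O)c1ccccc1 | starting material
9 | rac-6-[1-(2-acetyl-3-methoxyphenyl)-2-oxo-2-phenylethyl]-4-(benzyloxy)-2H-pyran-2-one | CC(=O)c1c(OC)cccc1C(C(=O)c1ccccc1)c1cc(OCc2ccccc2)cc(=O)o1 | intermediate
10 | rac-6-[1-(2-acetyl-3-hydroxyphenyl)-2-oxo-2-phenylethyl]-4-hydroxy-2H-pyran-2-one | CC(=O)c1c(O)cccc1C(C(=O)c1ccccc1)c1cc(O)cc(=O)o1 | intermediate
11 | (3R,4R)-3,8-dihydroxy-4-(4-hydroxy-2-oxo-2H-pyran-6-yl)-3-phenyl-3,4-dihydronaphthalen-1(2H)-one (phenyl cis to pyranone, OH trans to pyranone) | O=C1C[C@](O)(c2ccccc2)[C@H](c2cc(O)cc(=O)o2)c2cccc(O)c21 | intermediate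
12 | 3,8-dihydroxy-4-(4-hydroxy-2-oxo-2H-pyran-6-yl)-3-phenyl-3,4-dihydronaphthalen-1(2H)-one, mixture of stereoisomers | O=C1CC(O)(c2ccccc2)C(c2cc(O)cc(=O)o2)c2cccc(O)c21 | intermediate
13 | 6-(4,5-dihydroxy-2-phenylnaphthalen-1-yl)-4-hydroxy-2H-pyran-2-one | O=c1cc(O)cc(-c2c(-c3ccccc3)cc(O)c3c(O)cccc23)o1 | intermediate
14 | 3-[(dimethylamino)methyl]-6-(4,5-dihydroxy-2-phenylnaphthalen-1-yl)-4-hydroxy-2H-pyran-2-one | CN(C)Cc1c(O)cc(-c2c(-c3ccccc3)cc(O)c3c(O)cccc23)oc1=O | intermediate
15 | 6-(4,5-dihydroxy-2-phenylnaphthalen-1-yl)-3-methylidene-2H-pyran-2,4(3H)-dione | C=C1C(=O)C=C(-c2c(-c3ccccc3)cc(O)c3c(O)cccc23)OC1=O | intermediate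
16 | wailupemycin I: 6-[(1R,2R)-2,5-dihydroxy-4-oxo-2-phenyl-1,2,3,4-tetrahydronaphthalen-1-yl]-3-{[6-(4,5-dihydroxy-2-phenylnaphthalen-1-yl)-4-hydroxy-2-oxo-2H-pyran-3-yl]methyl}-4-hydroxy-2H-pyran-2-one | O=C1C[C@](O)(c2ccccc2)[C@H](c2cc(O)c(Cc3c(O)cc(-c4c(-c5ccccc5)cc(O)c5c(O)cccc45)oc3=O)c(=O)o2)c2cccc(O)c21 | target

## Step count and risk

Total steps: 8. Longest linear sequence: 7 (steps 1–6 and 8; the branch through step 7 is equally long).

The three steps most likely to fail:

**Step 4 (C-benzoylation of 7).** The carbanion is hindered and sits ortho to an enolizable acetyl group. Proton transfer to the methyl ketone enolate could trigger attack on the pyranone, and the Weinreb amide may react slowly. The fallback sets out from 7 and comes back at 9. The same lithium carbanion is trapped with the far more reactive benzaldehyde (aldol addition, −78 °C) to give the secondary alcohol 6-[1-(2-acetyl-3-methoxyphenyl)-2-hydroxy-2-phenylethyl]-4-(benzyloxy)-2H-pyran-2-one F1 as a diastereomer mixture. F1 is then oxidized with Dess–Martin periodinane (NaHCO3, CH2Cl2, 0 °C) to 9.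

**Step 6 (the proposed aldol with dynamic kinetic resolution).** Imine formation at a di-ortho-substituted ketone may be slow. The catalyst may be held as a stable Schiff base. The product may dehydrate to 13. The level and sense of induction are untested. The fallback uses known chemistry, sets out from 10 and comes back at 11. Compound 10 is cyclized with achiral pyrrolidine/AcOH (20 mol% each, EtOH, 25 °C; Kabbe-type enamine aldol) to the racemic trans-hydroxy/pyranone tetralone. The enantiomers are separated by preparative supercritical-fluid chromatography on an amylose tris(3,5-dimethylphenylcarbamate) phase. This gives 11 and its mirror image (3S,4S)-3,8-dihydroxy-4-(4-hydroxy-2-oxo-2H-pyran-6-yl)-3-phenyl-3,4-dihydronaphthalen-1(2H)-one F2. F2 and any cis diastereomer are not wasted, because the acid conditions of step 7 dehydrate them to 13.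

**Step 8 (crossed methylene bridging).** The iminium salt may also aminomethylate the electron-rich naphthalene-1,8-diol ring of 13. Amine elimination may be incomplete at 40 °C. The fallback sets out from 11 and 13 and comes back at 16. It is the classical dicoumarol-type Knoevenagel–Michael condensation with aqueous formaldehyde, a milder electrophile (11 : 13 : CH2O = 1 : 3 : 2, EtOH/H2O, 25 °C). The excess of achiral 13 channels 11 into the crossed dimer 16. Reverse-phase chromatography separates 16 from the homodimer 3,3'-methylenebis[6-(4,5-dihydroxy-2-phenylnaphthalen-1-yl)-4-hydroxy-2H-pyran-2-one] F3 and from a small amount of 3,3'-methylenebis{6-[(1R,2R)-2,5-dihydroxy-4-oxo-2-phenyl-1,2,3,4-tetrahydronaphthalen-1-yl]-4-hydroxy-2H-pyran-2-one} F4.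

## Further compounds

F1 | step 4 | 6-[1-(2-acetyl-3-methoxyphenyl)-2-hydroxy-2-phenylethyl]-4-(benzyloxy)-2H-pyran-2-one (diastereomer mixture) | CC(=O)c1c(OC)cccc1C(C(O)c1ccccc1)c1cc(OCc2ccccc2)cc(=O)o1
F2 | step 6 | (3S,4S)-3,8-dihydroxy-4-(4-hydroxy-2-oxo-2H-pyran-6-yl)-3-phenyl-3,4-dihydronaphthalen-1(2H)-one | O=C1C[C@@](O)(c2ccccc2)[C@@H](c2cc(O)cc(=O)o2)c2cccc(O)c21
F3 | step 8 | 3,3'-methylenebis[6-(4,5-dihydroxy-2-phenylnaphthalen-1-yl)-4-hydroxy-2H-pyran-2-one] | O=c1oc(-c2c(-c3ccccc3)cc(O)c3c(O)cccc23)cc(O)c1Cc1c(O)cc(-c2c(-c3ccccc3)cc(O)c3c(O)cccc23)oc1=O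
F4 | step 8 | 3,3'-methylenebis{6-[(1R,2R)-2,5-dihydroxy-4-oxo-2-phenyl-1,2,3,4-tetrahydronaphthalen-1-yl]-4-hydroxy-2H-pyran-2-one} | O=C1C[C@](O)(c2ccccc2)[C@H](c2cc(O)c(Cc3c(O)cc([C@@H]6c7cccc(O)c7C(=O)C[C@]6(O)c8ccccc8)oc3=O)c(=O)o2)c2cccc(O)c21
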